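Everything rests on opening rings A and D of the target across C1–C2 and C15'–C4'. In guaianolide numbering (primed atoms for the spiro half), C2 and C4' are adjacent, fully substituted and flanked by the C3 and C3' ketones, so they are the alkene of a cis-enedione, and C1 lies three atoms (C5, C4, C3) from C2. One intramolecular Diels–Alder reaction between a 1-silyloxy-2-vinylcycloheptene (ring B) and this tethered 2-silyloxy-enedione therefore closes both rings and sets C1, C2 and C4'. The precursor is a 1,2-seco-guaianolide dienol silyl ether whose C3 carbonyl belongs to a ring E silyloxy-enedione, released from a fused 3-silyloxyfuran; both halves derive from dehydrocostus lactone.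

Key step: step 22

Remark on the chemistry: centres that are destroyed later (the C3 and C3' carbinols, C10 of the seco half before step 11, epoxide carbons, the C4' carbinol, the endoperoxide bridgeheads) are carried as epimer mixtures, and their SMILES carry no configuration there.

Step 1
Reactants: 1 dehydrocostus lactone
Product: 2 3-hydroxydehydrocostus lactone (C3 epimers)
Conditions: SeO2 (0.5 equiv), t-BuOOH, CH2Cl2, 0 °C to rt
Reagents that add atoms: tert-butyl hydroperoxide, CC(C)(C)OO (oxygen relayed by SeO2)
Why: Riley allylic oxidation is established for this lactone at C3, the ring methylene allylic to C4=C15, and the carbinol configuration is immaterial because C3 is later oxidised or aromatised.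

Step 2
Reactants: 2 3-hydroxydehydrocostus lactone
Product: 3 dehydrozaluzanin C (3-ketone)
Conditions: DMP, CH2Cl2, rt
Reagents that add atoms: none
Why: Dess–Martin oxidation of the secondary allylic alcohol is neutral, spares the three exocyclic alkenes and makes C4=C15 electron-poor for the next step.

Step 3
Reactants: 3 dehydrozaluzanin C
Product: 4 10,14-epoxide of 3 (spiro-oxirane at C10)
Conditions: mCPBA, CH2Cl2, 0 °C
Reagents that add atoms: 3-chloroperoxybenzoic acid, OOC(=O)c1cccc(Cl)c1
Why: Prilezhaev epoxidation should select C10=C14 because it is the only alkene not conjugated to a carbonyl group, and the configuration of the spiro centre is irrelevant.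

Step 4
Reactants: 4 10,14-epoxide
Product: 5 C10 carbaldehyde (3,14-dioxo compound, C10 epimers)
Conditions: BF3·OEt2 (cat.), CH2Cl2, −78 °C
Reagents that add atoms: none
Why: Meinwald rearrangement, in which BF3-promoted opening to the tertiary C10 cation and a 1,2-hydride shift from C14 give the aldehyde; C10 becomes an epimerisable centre that is planarised in step 11.

Step 5
Reactants: 5 C10 carbaldehyde
Product: 6 10-vinyl ketone (C10 bears H and C14H=C15'H2)
Conditions: CH2I2, Zn, Ti(OiPr)4, THF, 0 °C to rt
Reagents that add atoms: diiodomethane, ICI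
Why: Takai methylenation is non-basic and converts aldehydes much faster than ketones or lactones, so only C14 should be methylenated and the Michael acceptors survive.

Step 6
Reactants: 6 10-vinyl ketone
Product: 7 cross-conjugated dienone (C1=C2, 3-ketone, C4=C15)
Conditions: IBX, DMSO, 70 °C
Reagents that add atoms: none
Why: IBX dehydrogenation runs through the enol, and since C4 carries no hydrogen the C3 ketone can desaturate only toward C2–C1.

Step 7
Reactants: 7 cross-conjugated dienone
Product: 8 bis-allylic 3-alcohol (C3 epimers)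
Conditions: NaBH4, CeCl3·7H2O, MeOH, −78 °C
Reagents that add atoms: none
Why: Luche reduction delivers hydride 1,2 to the dienone carbonyl at low temperature without conjugate reduction of the enone or the lactone methylene, and the C3 configuration is irrelevant.

Step 8
Reactants: 8 bis-allylic 3-alcohol
Product: 9 1,2-epoxy-3-alcohol
Conditions: VO(acac)2 (cat.), t-BuOOH, CH2Cl2, 0 °C
Reagents that add atoms: tert-butyl hydroperoxide, CC(C)(C)OO
Why: Hydroxyl-directed VO(acac)2-catalysed epoxidation touches only the two allylic alkenes and should prefer the more nucleophilic trisubstituted C1=C2 over the 1,1-disubstituted C4=C15, placing on C1 the oxygen that becomes the ring B ketone (epoxide syn to the hydroxyl, configuration irrelevant).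

Step 9
Reactants: 9 1,2-epoxy-3-alcohol
Product: 10 1,2-epoxy-3-ketone
Conditions: DMP, CH2Cl2, rt
Reagents that add atoms: none
Why: Dess–Martin oxidation returns the C3 ketone without opening the epoxide and so gives the alpha,beta-epoxy ketone needed for fragmentation.

Step 10
Reactants: 10 1,2-epoxy-3-ketone
Product: 12 1,2-seco enynone (ring B C1 ketone; C10 vinyl; C5 but-1-en-3-yn-2-yl), via epoxy tosylhydrazone 11 (not isolated)
Conditions: TsNHNH2, AcOH, CH2Cl2, −20 °C to rt
Reagents that add atoms: none
Why: Eschenmoser–Tanabe fragmentation, in which the epoxy tosylhydrazone collapses in a Grob-type manner with loss of N2 and sulfinate, cuts C1–C2 to leave the C1 ketone and the C2≡C3 alkyne while C5, C6 and C7 are untouched.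

Step 11
Reactants: 12 1,2-seco enynone
Product: 13 dienyl acetate (C1 enol acetate, C1=C10 conjugated to the vinyl group)
Conditions: isopropenyl acetate, TsOH (cat.), 60 °C
Reagents that add atoms: isopropenyl acetate, CC(=C)OC(C)=O
Why: Acid-catalysed enol acetylation under equilibrating conditions should give the conjugated dienyl acetate, because the C1=C5 isomer suffers allylic strain from the branched C4 substituent, and it masks the ketone while storing the regiochemistry of the later dienol ether.

Step 12
Reactants: 2 3-hydroxydehydrocostus lactone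
Product: 14 4',15'-epoxy-3'-alcohol
Conditions: VO(acac)2 (cat.), t-BuOOH, CH2Cl2, 0 °C
Reagents that add atoms: tert-butyl hydroperoxide, CC(C)(C)OO
Why: Directed VO(acac)2-catalysed epoxidation of the allylic alcohol oxidises C4'=C15' only and leaves C10'=C14' and the lactone methylene, and the epoxide configuration is irrelevant.

Step 13
Reactants: 14 4',15'-epoxy-3'-alcohol
Product: 15 3'-O-TBS ether of 14
Conditions: TBSCl, imidazole, DMF, rt
Reagents that add atoms: tert-butyldimethylsilyl chloride, C[Si](C)(Cl)C(C)(C)C
Why: Standard silylation protects the C3' hydroxyl so that the glycol cleavage of the next step cannot cut the C3'–C4' bond.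

Step 14
Reactants: 15 3'-O-TBS epoxide
Product: 16 15'-nor-4'-ketone (3'-OTBS)
Conditions: H5IO6, Et2O–THF, 0 °C to rt
Reagents that add atoms: periodic acid, OI(O)(O)(O)(O)=O (supplies the carbonyl oxygen, directly or through its water)
Why: Periodic acid hydrolyses the spiro-epoxide and cleaves the resulting 1,2-diol in one operation (Malaprade cleavage), excising C15' as formaldehyde and leaving the C4' ketone as the only electrophilic carbonyl of ring E.

Step 15
Reactants: 13 dienyl acetate; 16 15'-nor-4'-ketone
Product: 17 propargylic alcohol (C2–C4' bond; C4'–OH, 3'-OTBS)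
Conditions: InBr3 (0.2 equiv), iPr2NEt (0.5 equiv), CH2Cl2, 40 °C
Reagents that add atoms: none
Why: InBr3-catalysed addition of a terminal alkyne to a ketone (dual activation by InBr3 and a hindered amine) needs no strong base, so the lactone methylenes and the enol acetate should survive, and it forms the C2–C4' bond at the only ketone, the C4' configuration being irrelevant.

Step 16
Reactants: 17 propargylic alcohol
Product: 18 3',4'-diol
Conditions: HF·pyridine, THF, 0 °C to rt
Reagents that add atoms: none
Why: Acidic fluoride desilylation frees the C3' hydroxyl without touching the enol acetate or the tertiary propargylic alcohol.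

Step 17
Reactants: 18 3',4'-diol
Product: 19 4'-hydroxy-3'-ketone
Conditions: DMP, CH2Cl2, rt
Reagents that add atoms: none
Why: Dess–Martin oxidation can only oxidise the secondary C3' alcohol and so gives the tertiary alpha-ketol.

Step 18
Reactants: 19 4'-hydroxy-3'-ketone
Product: 20 4'-acetate (alpha-acetoxy alkynyl ketone)
Conditions: Ac2O, DMAP, Et3N, CH2Cl2, rt to 40 °C
Reagents that add atoms: acetic anhydride, CC(=O)OC(C)=O
Why: DMAP-catalysed acetylation of the tertiary propargylic alcohol installs the group that will migrate, and doing it after the oxidation avoids acetyl migration to the C3' oxygen.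

Step 19
Reactants: 20 4'-acetate
Product: 21 3-acetoxyfuran (furan oxygen between C3 and C3'; OAc on C2; fused to ring E)
Conditions: AgBF4 (5 mol %), CH2Cl2, rt, dark
Reagents that add atoms: none
Why: AgBF4-catalysed cycloisomerisation of alpha-acyloxy beta,gamma-alkynyl ketones, a [3,3] acyloxy shift to the acyloxy allene followed by 1,2-acyloxy migration and ring closure, is a known furan synthesis that moves the acetate from C4' to C2 while the C3' carbonyl oxygen closes onto C3, and the C1 enol acetate is not nucleophilic enough to compete.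

Step 20
Reactants: 21 3-acetoxyfuran
Product: 23 bis-TBS furan-diene (C2–OTBS furan; C1–OTBS dienol ether), via bis(tributylstannyl) dienolate 22 (not isolated)
Conditions: Bu3SnOMe, THF, 50 °C; then TBSOTf, CH2Cl2, −78 to 0 °C
Reagents that add atoms: tert-butyldimethylsilyl trifluoromethanesulfonate, C[Si](C)(OS(=O)(=O)C(F)(F)F)C(C)(C)C
Why: Bu3SnOMe cleaves enol acetates to tributyltin enolates without free base, and the silyl triflate then O-silylates both the furan-3-olate and the dienolate with retention of the regiochemistry fixed in step 11.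

Step 21
Reactants: 23 bis-TBS furan-diene
Product: 25 cycloaddition precursor (dienol silyl ether tethered to the 2-silyloxy-enedione; used crude), via furan endoperoxide 24 (not isolated)
Conditions: O2, visible light, tetraphenylporphyrin (cat.), CH2Cl2, −78 °C; then Me2S, −78 to −20 °C
Reagents that add atoms: dioxygen, O=O
Why: Singlet oxygen should add [4+2] across the furan alpha-carbons C3 and C3' far faster than it attacks the hindered silyloxy diene, and reduction of the endoperoxide with dimethyl sulfide opens it to the enedione with the C3 and C3' carbonyls necessarily cis (CIP descriptor E).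

Step 22
Reactants: 25 cycloaddition precursor
Product: 26 cycloadduct (rings A and D closed; C1–OTBS, C2–OTBS, C10=C14)
Conditions: toluene (2 mM), BHT, 60–90 °C
Reagents that add atoms: none
Why: Heating the dilute solution brings the 1-silyloxy diene (C1=C10–C14=C15') onto the doubly acyl-activated C2=C4' alkene in a concerted but asynchronous [4+2] cycloaddition, the nucleophilic C15' bonding to C4' ahead of the demanding C1–C2 bond, which joins two fully substituted carbons and is feasible because it is intramolecular and because C2 and C4' are already bonded to each other. It is a type 1 intramolecular Diels–Alder reaction with a three-atom tether, and the closest known class is the cycloaddition of furan-derived cis-enediones with oxygenated dienes. Ring D (six-membered) is the ring made by the cycloaddition itself, and ring A (five-membered) closes at the same time as the tether ring through C1–C2, the only mode that the C5–C4–C3 tether allows. Suprafacial addition copies the alkene geometry into the relative configuration of C2 and C4' (C3 and C3' cis, the C2 oxygen cis to C5' on ring D), and the tether delivers the dienophile to the face of C1 that carries C4 (anti to H-5), which fixes C1. The selectivity that the step needs is the choice of dienophile face: only the transition state with the C3 carbonyl tucked under the diene (cis fusion of rings A and D, C1–O and C2–O syn) gives the required absolute configuration at C2 and C4', and it should be favoured because the trans-fused alternative strains the conjugated three-atom tether, although it places the diene over the ring E face that carries C6'. Dilution and a radical inhibitor suppress intermolecular cycloaddition with the alpha-methylene lactones.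

Step 23
Reactants: 26 cycloadduct
Product: 27 C2-O-TBS ether of the target (C1=C10 alkene)
Conditions: Et3SiH, BF3·OEt2, 2,6-di-tert-butyl-4-methylpyridine, CH2Cl2, −78 to −40 °C
Reagents that add atoms: none
Why: Ionic reduction, in which BF3 ionises the tertiary allylic C1 silyl ether (the C2 ether, flanked by two ketones, cannot ionise) and Et3SiH delivers hydride to the less hindered C14 terminus of the C1–C10–C14 allyl cation, should give the tetrasubstituted C1=C10 alkene and erase the C1 stereocentre.

Step 24
Reactants: 27 C2-O-TBS ether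
Product: 28 target CNP0269880.2
Conditions: HF·pyridine, THF, 0 °C to rt
Reagents that add atoms: none
Why: Acidic fluoride removes the hindered tertiary silyl ether without the basic conditions that could trigger retro-aldol cleavage of the C2–C4' bond or additions to the Michael acceptors.

Compound list
1 | dehydrocostus lactone (guaia-4(15),10(14),11(13)-trien-12,6α-olide) | C=C1CC[C@@H]2[C@@H]([C@@H]3[C@H]1CCC3=C)OC(=O)C2=C | starting material
2 | 3-hydroxydehydrocostus lactone (C3 epimers) | C=C1CC[C@@H]2[C@@H]([C@@H]3[C@H]1CC(O)C3=C)OC(=O)C2=C | intermediate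
3 | dehydrozaluzanin C | C=C1CC[C@@H]2[C@@H]([C@@H]3[C@H]1CC(=O)C3=C)OC(=O)C2=C | intermediate
4 | 10,14-epoxydehydrozaluzanin C | C1OC12CC[C@@H]3[C@@H]([C@@H]4[C@H]2CC(=O)C4=C)OC(=O)C3=C | intermediate
5 | C10 carbaldehyde (3,14-dioxoguaia-4(15),11(13)-dien-12,6α-olide, C10 epimers) | O=CC1CC[C@@H]2[C@@H]([C@@H]3[C@H]1CC(=O)C3=C)OC(=O)C2=C | intermediate
6 | 10-vinyl ketone (C10: H and C14H=C15'H2) | C=CC1CC[C@@H]2[C@@H]([C@@H]3[C@H]1CC(=O)C3=C)OC(=O)C2=C | intermediate
7 | cross-conjugated dienone (C1=C2, C3=O, C4=C15) | C=CC1CC[C@@H]2[C@@H]([C@@H]3C1=CC(=O)C3=C)OC(=O)C2=C | intermediate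
8 | bis-allylic 3-alcohol | C=CC1CC[C@@H]2[C@@H]([C@@H]3C1=CC(O)C3=C)OC(=O)C2=C | intermediate
9 | 1,2-epoxy-3-alcohol | C=CC1CC[C@@H]2[C@@H]([C@@H]3C14OC4C(O)C3=C)OC(=O)C2=C | intermediate
10 | 1,2-epoxy-3-ketone | C=CC1CC[C@@H]2[C@@H]([C@@H]3C14OC4C(=O)C3=C)OC(=O)C2=C | intermediate
11 | C3 tosylhydrazone of 10 | C=CC1CC[C@@H]2[C@@H]([C@@H]3C14OC4C(=NNS(=O)(=O)c4ccc(C)cc4)C3=C)OC(=O)C2=C | intermediate
12 | 1,2-seco enynone (ring B C1 ketone, C10 vinyl, C5 but-1-en-3-yn-2-yl, 6,12-lactone) | C#CC(=C)[C@@H]1[C@H]2OC(=O)C(=C)[C@@H]2CCC(C=C)C1=O | intermediate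
13 | dienyl acetate (C1–OAc, C1=C10, C10 vinyl) | C#CC(=C)[C@@H]1[C@H]2OC(=O)C(=C)[C@@H]2CCC(C=C)=C1OC(C)=O | intermediate
14 | 4',15'-epoxy-3'-hydroxyguaia-10'(14'),11'(13')-dien-12',6'α-olide | C=C1CC[C@@H]2[C@@H]([C@@H]3[C@H]1CC(O)C34CO4)OC(=O)C2=C | intermediate
15 | 3'-O-TBS ether of 14 | C=C1CC[C@@H]2[C@@H]([C@@H]3[C@H]1CC(O[Si](C)(C)C(C)(C)C)C34CO4)OC(=O)C2=C | intermediate
16 | 3'-(TBS-oxy)-4'-oxo-15'-norguaia-10'(14'),11'(13')-dien-12',6'α-olide | C=C1CC[C@@H]2[C@@H]([C@@H]3[C@H]1CC(O[Si](C)(C)C(C)(C)C)C3=O)OC(=O)C2=C | intermediate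
17 | propargylic alcohol (C4'–OH, C3'–OTBS, C2≡C3 link to the dienyl acetate) | C=C(C#CC1(O)C(O[Si](C)(C)C(C)(C)C)C[C@H]2C(=C)CC[C@H]3C(=C)C(=O)O[C@@H]3[C@@H]12)[C@@H]1[C@H]2OC(=O)C(=C)[C@@H]2CCC(C=C)=C1OC(C)=O | intermediate
18 | 3',4'-diol | C=C(C#CC1(O)C(O)C[C@H]2C(=C)CC[C@H]3C(=C)C(=O)O[C@@H]3[C@@H]12)[C@@H]1[C@H]2OC(=O)C(=C)[C@@H]2CCC(C=C)=C1OC(C)=O | intermediate
19 | 4'-hydroxy-3'-ketone | C=C(C#CC1(O)C(=O)C[C@H]2C(=C)CC[C@H]3C(=C)C(=O)O[C@@H]3[C@@H]12)[C@@H]1[C@H]2OC(=O)C(=C)[C@@H]2CCC(C=C)=C1OC(C)=O | intermediate
20 | 4'-acetoxy-3'-ketone | C=C(C#CC1(OC(C)=O)C(=O)C[C@H]2C(=C)CC[C@H]3C(=C)C(=O)O[C@@H]3[C@@H]12)[C@@H]1[C@H]2OC(=O)C(=C)[C@@H]2CCC(C=C)=C1OC(C)=O | intermediate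
21 | 3-acetoxyfuran (O between C3 and C3', OAc on C2, fused to ring E) with C1 dienyl acetate | C=C(C1=C(OC(C)=O)C2=C(O1)C[C@H]3C(=C)CC[C@H]4C(=C)C(=O)O[C@@H]4[C@@H]23)[C@@H]1[C@H]2OC(=O)C(=C)[C@@H]2CCC(C=C)=C1OC(C)=O | intermediate
22 | bis(tributylstannyl) furanolate-dienolate | C=C(C1=C(O[Sn](CCCC)(CCCC)CCCC)C2=C(O1)C[C@H]3C(=C)CC[C@H]4C(=C)C(=O)O[C@@H]4[C@@H]23)[C@@H]1[C@H]2OC(=O)C(=C)[C@@H]2CCC(C=C)=C1O[Sn](CCCC)(CCCC)CCCC | intermediate
23 | bis-TBS furan-diene (C2–OTBS furan, C1–OTBS dienol ether) | C=C(C1=C(O[Si](C)(C)C(C)(C)C)C2=C(O1)C[C@H]3C(=C)CC[C@H]4C(=C)C(=O)O[C@@H]4[C@@H]23)[C@@H]1[C@H]2OC(=O)C(=C)[C@@H]2CCC(C=C)=C1O[Si](C)(C)C(C)(C)C | intermediate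
24 | furan endoperoxide (O–O bridge between C3 and C3') | C=C(C12OOC3(O1)C[C@H]4C(=C)CC[C@H]5C(=C)C(=O)O[C@@H]5[C@H]4C3=C2O[Si](C)(C)C(C)(C)C)[C@@H]1[C@H]2OC(=O)C(=C)[C@@H]2CCC(C=C)=C1O[Si](C)(C)C(C)(C)C | intermediate
25 | cycloaddition precursor: ring B dienol TBS ether tethered through C5–C4(=CH2)–C3(=O) to the (E)-2-(TBS-oxy)-enedione of ring E (C3 and C3' carbonyls cis) | C=C(C(=O)/C(O[Si](C)(C)C(C)(C)C)=C5\C(=O)C[C@H]6C(=C)CC[C@H]7C(=C)C(=O)O[C@@H]7[C@@H]56)[C@@H]1[C@H]2OC(=O)C(=C)[C@@H]2CCC(C=C)=C1O[Si](C)(C)C(C)(C)C | intermediate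
26 | cycloadduct (C1 and C2 OTBS cis, C10=C14, spiro C4') | C=C1C(=O)[C@]2(O[Si](C)(C)C(C)(C)C)[C@@]3(O[Si](C)(C)C(C)(C)C)C(CC[C@H]4C(=C)C(=O)O[C@@H]4[C@@H]13)=CC[C@]21C(=O)C[C@H]2C(=C)CC[C@H]3C(=C)C(=O)O[C@@H]3[C@H]21 | intermediate
27 | C2-O-TBS ether of the target | C=C1C(=O)[C@]2(O[Si](C)(C)C(C)(C)C)C3=C(CC[C@H]4C(=C)C(=O)O[C@@H]4[C@@H]13)CC[C@]21C(=O)C[C@H]2C(=C)CC[C@H]3C(=C)C(=O)O[C@@H]3[C@H]21 | intermediate
28 | CNP0269880.2 | C=C1C(=O)[C@]2(O)C3=C(CC[C@H]4C(=C)C(=O)O[C@@H]4[C@@H]13)CC[C@]21C(=O)C[C@H]2C(=C)CC[C@H]3C(=C)C(=O)O[C@@H]3[C@H]21 | target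

Total step count: 24. Longest linear sequence: 21 steps (steps 1–11 and 15–24, from 1 through 13 and 17 to 28).

The three steps most likely to fail

First, step 22, the cycloaddition. It may be slower than isomerisation of the enedione about C2=C4' or migration of a silyl group, because the C1–C2 bond joins two fully substituted carbons and the diene has to approach the more hindered face of ring E. The fallback gives up the concerted thermal mode and forms the same two bonds stepwise by ionic chemistry: 25 is treated at −78 °C in CH2Cl2 with substoichiometric Me2AlCl, so that a vinylogous Mukaiyama–Michael addition of C15' to C4' is followed by Mukaiyama aldol closure of the resulting C2 enolate onto the C1 silyloxocarbenium ion. The fallback sets out from 25 and comes back to the route at 26; it forms no compound outside the compound list, which the entry F0 records.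

Second, step 23, the ionic reduction. The C1–C10–C14 cation may rearrange (1,2-shift of an acyl group or a ring bond from C2, or proton loss to a diene), or acid may protonate the exocyclic alkenes faster than hydride is delivered to C14. The fallback replaces the cation by a radical: 26 is desilylated with HF·pyridine to the C1,C2-diol of the cycloadduct F1, which 1,1'-thiocarbonyldiimidazole and DMAP in toluene at 80 °C should close to the cyclic thionocarbonate F2. Barton–McCombie-type fragmentation with (Me3Si)3SiH and AIBN should break the allylic C1–O bond and transfer hydrogen to C14 of the allyl radical, giving the S-silyl thiocarbonate F3, and hydrolytic work-up then releases the C2 hydroxyl. The fallback sets out from 26 and comes back to the route at 28.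

Third, step 21, the furan oxidation. Singlet oxygen may also consume the silyl dienol ether, or a silyl group may transfer to the peroxide while the endoperoxide collapses, so that the diene or the enedione geometry is lost. The fallback oxidises before any silyl enol ether exists: 21, in which both oxygens are still acetylated and the dienyl acetate is a poor singlet-oxygen acceptor, is photooxygenated (O2, visible light, tetraphenylporphyrin, −78 °C) to the acetoxyfuran endoperoxide F4 and reduced in the same flask with Me2S to the acetoxy-enedione dienyl acetate F5. This is cyclised thermally in dilute toluene to the bis-acetate cycloadduct F6, reduced with Et3SiH and BF3·OEt2 at the tertiary allylic acetate to the C2 acetate of the target F7, and deacetylated with Sc(OTf)3 in aqueous methanol. The fallback sets out from 21 and comes back to the route at 28.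

Further compounds
F0 | step 22 | none | none
F1 | step 23 | C1,C2-diol of the cycloadduct | C=C1C(=O)[C@]2(O)[C@@]3(O)C(CC[C@H]4C(=C)C(=O)O[C@@H]4[C@@H]13)=CC[C@]21C(=O)C[C@H]2C(=C)CC[C@H]3C(=C)C(=O)O[C@@H]3[C@H]21
F2 | step 23 | cyclic thionocarbonate | C=C1C(=O)[C@]2(OC(=S)O6)[C@@]36C(CC[C@H]4C(=C)C(=O)O[C@@H]4[C@@H]13)=CC[C@]21C(=O)C[C@H]2C(=C)CC[C@H]3C(=C)C(=O)O[C@@H]3[C@H]21
F3 | step 23 | S-silyl thiocarbonate | C=C1C(=O)[C@]2(OC(=O)S[Si]([Si](C)(C)C)([Si](C)(C)C)[Si](C)(C)C)C3=C(CC[C@H]4C(=C)C(=O)O[C@@H]4[C@@H]13)CC[C@]21C(=O)C[C@H]2C(=C)CC[C@H]3C(=C)C(=O)O[C@@H]3[C@H]21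
F4 | step 21 | acetoxyfuran endoperoxide | C=C(C12OOC3(O1)C[C@H]4C(=C)CC[C@H]5C(=C)C(=O)O[C@@H]5[C@H]4C3=C2OC(C)=O)[C@@H]1[C@H]2OC(=O)C(=C)[C@@H]2CCC(C=C)=C1OC(C)=O
F5 | step 21 | acetoxy-enedione dienyl acetate | C=C(C(=O)/C(OC(C)=O)=C5\C(=O)C[C@H]6C(=C)CC[C@H]7C(=C)C(=O)O[C@@H]7[C@@H]56)[C@@H]1[C@H]2OC(=O)C(=C)[C@@H]2CCC(C=C)=C1OC(C)=O
F6 | step 21 | bis-acetate cycloadduct | C=C1C(=O)[C@]2(OC(C)=O)[C@@]3(OC(C)=O)C(CC[C@H]4C(=C)C(=O)O[C@@H]4[C@@H]13)=CC[C@]21C(=O)C[C@H]2C(=C)CC[C@H]3C(=C)C(=O)O[C@@H]3[C@H]21
F7 | step 21 | C2 acetate of the target | C=C1C(=O)[C@]2(OC(C)=O)C3=C(CC[C@H]4C(=C)C(=O)O[C@@H]4[C@@H]13)CC[C@]21C(=O)C[C@H]2C(=C)CC[C@H]3C(=C)C(=O)O[C@@H]3[C@H]21
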